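## Analysis of the target

Atom numbers (C1 to C26, heteroatoms included in the count) follow the order of the target SMILES. The molecule is a pentacyclic C22 hydroquinone. Its benzene ring (C19, C20, C22, C23, C24, C26) is fused to cyclopentane ring D (C6, C13, C26, C19, C18), and cyclohexene ring C (C6, C13, C14, C15, C17, C18; C16 methyl on C15, C15=C17) spans C13 and C18, so that rings C and D form a benzo-fused bicyclo[3.2.1]octene with C6 as the one-carbon bridge. Cyclohexane-1,4-dione ring B (C6, C7, C9, C10, C11, C13) is fused along C6–C13, and cyclopentane ring A (C4, C5, C6, C7, C9) turns it into a second bicyclo[3.2.1]octane whose one-carbon bridge is the C7 ketone. Of the five stereocentres, C13 and C18 are bridgeheads and necessarily cis; at C6 the C5 methylene lies over the C14–C15–C17 bridge and C7 over the arene; C9 is dictated by the A/B cage. Only C4 is free: its isopropenyl group is exo, on the side of the C7 carbonyl and trans to C10 on ring A. The difficulties are the adjacent quaternary carbons C6 and C13, the air-sensitive hydroquinone, two acid-sensitive alkenes, and three carbonyl carbons (C7, C11 and the precursor of C15) that must be told apart. The strategy rests on ring C: C14–C15–C17 bridges C13 and C18 of an indane whose C2 carbon (C6) is quaternary, the pattern of a three-carbon unit added across the termini of a 2,2-disubstituted 2H-indene.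

## Retrosynthetic reasoning

**30 from 28 (via 29).** The two phenolic O–H groups are traced back to methyl ethers. A free hydroquinone would not survive radical bromination, zinc, enolate or Lewis acid chemistry, whereas the 1,4-dimethoxyarene is robust, and its ortho-methoxy groups stabilise the benzylic radicals and cations used earlier. The forward step is an oxidative demethylation to quinone 29 and its reduction, which must spare two ketones and two alkenes.

**28 from 27 (C4–C9, ring A).** C9 is β to the C11 carbonyl and C4 is two atoms away from C6, so a carbon nucleophile at C4 can add conjugately to an enedione. An ene reaction of a prenyl group is not used. A concerted ene process must pass a methyl hydrogen to C10, which holds C2 over ring B and gives the C4 epimer, with isopropenyl cis to C10. An allylsilane adds stepwise through an open transition state and loses silicon to give the isopropenyl alkene regiospecifically. For this, C7 must be a ketone and not the ketal, so that the exo position next to C7 is unhindered.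

**27 from 23 (via 26, 25, 24).** These are functional-group changes on the C6 arm and at C7, with a cut at C4=C2. The allylsilane comes from aldehyde 25 by Wittig olefination, the aldehyde from alcohol 24, and the alcohol from silyl ether 23. The C7 ketal is kept until the olefination is done, because a phosphorus ylide would attack an enedione.

**23 from 21 (via 22; C15–C16).** The methyl group is put on by cross-coupling of the C15 enol triflate 22. The triflate comes from kinetic deprotonation at C17, since C14 is neopentylic next to quaternary C13. This is chemoselective only if C15 is the sole enolisable carbonyl, which is true for enone 21. Its C9=C10 bond removes the C10 hydrogens, C13 is quaternary and C7 carries no hydrogen.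

**21 from 20 (C9=C10).** Dehydrogenation of the C11 ketone is site-selective by structure. The C15 ketone cannot be desaturated, because C13 is quaternary and C18 is a bridgehead (Bredt's rule). The same double bond later serves as the acceptor for ring A.

**20 from 16 and 17 (C13–C14 and C17–C18, ring C).** These are the only two ring C bonds that do not belong to the indane. Cutting them returns a purchasable ring system, a symmetrical three-carbon unit (17 as an oxyallyl cation equivalent) and two benzylic carbons that can each carry a bromide. The forward reaction is a (4+3) cycloaddition onto the transient 2H-indene 18, followed by debromination of 19. It must create quaternary C13 and the C18 stereocentre on the face of C6 that bears C5.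

**16 from 15 (C13–Br, C18–Br).** Both positions are benzylic and flank quaternary C6, so radical bromination reaches them and neither bromide can eliminate.

**15 from 13 (via 14; C11–C13, ring B).** C13 is the carbonyl carbon of the starting indanone. Acyl-anion addition of the C11 aldehyde to it (crossed benzoin) sets up the 1,4-dioxygenation of ring B directly, and the surplus C13 hydroxyl of 14 is removed reductively.

**13 from 8 (via 12, 11, 10, 9; C7–C9).** C9, C10 and C11 arrive as a butenyl Grignard unit that adds once to the lactone carbonyl of 8. The C7 ketone is ketalised while C11 is still an alkene, the one stage at which C7 and C11 are unambiguously different. The alkene is then cleaved to the aldehyde.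

**8 from 1, 2 and 4 (via 5 and 3; C6–C5 and C6–C7).** Quaternary C6 is set by asymmetric allylic alkylation of β-keto ester 3 with 4. The ester carbon becomes C7, and the allyl group, shortened by ozonolysis, becomes C5–C4. Lactone 8 forms on reduction and is the mono-addition acceptor for the Grignard step.

## Alternatives that were turned down

**Alternative 1:** The benzene ring is cut at C19–C26, C20–C22 and C23–C24, so that the arene and ring D are made last. Diyne A2, carrying a (pinacolboryl)ethynyl group on C13 and on C18 of the finished cage, would be co-cyclotrimerised with ethyne A3 on a rhodium or cobalt catalyst to the aryl bis(boronate) A1, whose C–B bonds are then oxidised to the phenols.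
- For it: the 1,6-diyne tether is ideal, the third alkyne is symmetrical, and no hydroquinone protecting group is needed. Unmasking phenols by C–B oxidation is milder than oxidative demethylation, and on this point it is stronger than the chosen route.
- Against it: A2 must contain rings A, B and C and all five stereocentres, with two cis alkynyl groups, one on a quaternary carbon next to a ketone. It has to be built without the benzene ring that templates C13 and C18 in the chosen route. A3 oligomerises, and the two alkenes of A2 can enter the metallacycle.
- Comparison: the chosen strategy buys ring D and the arene in 1 and spends its risk on one ring. It pays with a late oxidative demethylation.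

**Alternative 2:** The cut is at C6–C13 and C9–C10. Ionisation of the C13 chloride of A5 would give a 2-siloxyallyl cation (C13–C11–C10) that adds across C6 and C9 of the tethered 5,5-dimethoxycyclopentadiene unit, closing rings B and D (and ring C with them) to give the acetyl enone A4.
- For it: oxyallyl cation plus cyclopentadiene is the textbook route to a bicyclo[3.2.1]octenone, and here it would deliver the A/B cage, three rings and C6, C9 and C13 in one step. The C15 methyl alkene is already in place and the C4 acetyl group can be equilibrated to the exo position. On ring count, on the C15 regiochemistry and on C4 control it is stronger than the chosen route.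
- Against it: the C6–C13 bond would join two fully substituted carbons in the bond-forming step. The diene carries an acetyl group and is a poor partner for an electrophile, and cyclopentadienone ketals dimerise readily. A5 is a functionalised benzocycloheptene with a defined C18 centre and is itself a long synthesis.
- Comparison: the chosen strategy has C6–C13 from the start and only has to bond a CH2 terminus to C13. It offers a short, reliable approach to the cycloaddition precursor in place of the higher complexity gain.

**Alternative 3:** The cut is at C13–C26 and C18–C19. Desilylation of the bicyclic silyl enol ether A8 in the presence of 3,6-dimethoxybenzyne A7 would let C13 add to the aryne and the resulting aryl anion add 1,4 to the ring C enone at C18, closing ring D to give triketone A6.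
- For it: it is convergent, the aryne is symmetrical, C13 and C18 are forced cis, and no transient ortho-quinoid diene or benzylic bromination is needed. In convergency it is stronger than the chosen route.
- Against it: an aryl anion generated next to the C11 carbonyl normally attacks that carbonyl, leading to four-ring closure and C–C insertion, rather than a remote enone, and it is quenched by the many acidic hydrogens of a triketone. A6 still lacks ring A and the C15 methyl alkene, with three unprotected ketones to differentiate and a prenyl group whose ene closure would give the wrong C4 epimer.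
- Comparison: the chosen strategy carries C7 as a ketal through the cycloaddition, so the later carbonyl chemistry can be ordered, and its diene termini are exactly the two atoms to be bonded.

Key step: step 12

Assumption: the ligand enantiomer that leads to (S)-5 in step 2 can be assigned by a test reaction.

## Route

Step 1
Reactants: 1 4,7-dimethoxy-1-indanone; 2 dimethyl carbonate
Product: 3 methyl 4,7-dimethoxy-1-oxoindane-2-carboxylate (racemic)
Conditions: NaH (2.2 equiv), 2 (5 equiv), THF, 65 °C; aq. HCl
Reagents that add atoms: none
Why: Crossed Claisen condensation of the ketone enolate with the carbonate; C6 is the only enolisable position and the product is held as its sodium enolate, which drives the acylation.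

Step 2
Reactants: 3 methyl 4,7-dimethoxy-1-oxoindane-2-carboxylate; 4 allyl acetate
Product: 5 methyl (S)-2-allyl-4,7-dimethoxy-1-oxoindane-2-carboxylate
Conditions: [Pd(C3H5)Cl]2 (1 mol %), trans-N,N'-cyclohexane-1,2-diylbis[2-(diphenylphosphanyl)benzamide] (3 mol %, enantiomer chosen for the (S)-keto ester), 1,1,3,3-tetramethylguanidine (1.2 equiv), toluene, 0 °C
Reagents that add atoms: none
Why: Palladium-catalysed asymmetric allylic alkylation (Tsuji–Trost type) of a cyclic β-keto ester; the chiral ligand pocket differentiates the faces of the prochiral enolate and so sets quaternary C6.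

Step 3
Reactants: 5 methyl (S)-2-allyl-4,7-dimethoxy-1-oxoindane-2-carboxylate
Product: 8 spiro hydroxy γ-lactone (C13 epimers), via keto aldehyde 6 (not isolated), via diol ester 7 (not isolated)
Conditions: O3, CH2Cl2–MeOH, −78 °C; Me2S; then NaBH4, 0 → 25 °C; aq. HCl
Reagents that add atoms: ozone ([O-][O+]=O)
Why: Ozonolysis of the only alkene, borohydride reduction of the aldehyde and of the aryl ketone, and spontaneous γ-lactonisation of the primary hydroxyl onto the neighbouring methyl ester; the C13 carbinol configuration is irrelevant because it is oxidised in step 6.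

Step 4
Reactants: 8 spiro hydroxy γ-lactone
Product: 9 hydroxy ketone diol with pent-4-enoyl group on C6 (in equilibrium with its lactol)
Conditions: CH2=CHCH2CH2MgBr (3 equiv), THF, −78 → 0 °C; aq. NH4Cl
Reagents that add atoms: but-3-enylmagnesium bromide (C=CCC[Mg]Br)
Why: Single Grignard addition to a lactone: the magnesium lactolate is stable at low temperature and quaternary C6 slows a second addition; one equivalent is consumed by the free hydroxyl.

Step 5
Reactants: 9 hydroxy ketone diol
Product: 10 primary tert-butyldimethylsilyl ether
Conditions: TBSCl (1.1 equiv), imidazole, DMF, 0 °C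
Reagents that add atoms: tert-butyldimethylsilyl chloride (CC(C)(C)[Si](C)(C)Cl)
Why: Selective silylation of the primary hydroxyl, which drains the lactol equilibrium; the neopentylic secondary benzylic carbinol reacts much more slowly.

Step 6
Reactants: 10 primary tert-butyldimethylsilyl ether
Product: 11 2-acylindanone (C7 and C13 ketones)
Conditions: Dess–Martin periodinane, NaHCO3, CH2Cl2, 25 °C
Reagents that add atoms: none
Why: Dess–Martin oxidation of the secondary benzylic alcohol; buffered neutral conditions avoid retro-Claisen cleavage of the non-enolisable 1,3-diketone.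

Step 7
Reactants: 11 2-acylindanone
Product: 12 C7 ethylene ketal
Conditions: Me3SiOCH2CH2OSiMe3 (3 equiv), Me3SiOTf (5 mol %), CH2Cl2, −78 → −20 °C; pyridine
Reagents that add atoms: 1,2-bis(trimethylsilyloxy)ethane (C[Si](C)(C)OCCO[Si](C)(C)C)
Why: Silyl triflate-catalysed aprotic ketalisation; the dialkyl ketone C7 reacts, whereas the C13 ketone is conjugated to the ortho-methoxy arene (vinylogous ester) and flanked by quaternary C6, and the silyl ether survives.

Step 8
Reactants: 12 C7 ethylene ketal
Product: 13 keto aldehyde (C11 aldehyde)
Conditions: O3, CH2Cl2, pyridine, −78 °C; PPh3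
Reagents that add atoms: ozone ([O-][O+]=O)
Why: Ozonolysis of the sole alkene unmasks C11; at −78 °C with controlled ozone dosage the terminal alkene is consumed well before the dimethoxyarene.

Step 9
Reactants: 13 keto aldehyde
Product: 14 tricyclic α-ketol (ring B closed; C13 hydroxyl; B/D cis)
Conditions: 3-benzyl-5-(2-hydroxyethyl)-4-methylthiazolium chloride (20 mol %), DBU (40 mol %), t-BuOH, 40 °C
Reagents that add atoms: none
Why: Intramolecular crossed benzoin reaction under N-heterocyclic carbene catalysis: the acyl-anion equivalent of the C11 aldehyde adds to the C13 ketone and closes six-membered ring B; the tether can only reach the C13 face on the side of C7, so the fusion is cis.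

Step 10
Reactants: 14 tricyclic α-ketol
Product: 15 tricyclic keto ketal (C13–H)
Conditions: SmI2 (3 equiv), THF–MeOH, −78 → 0 °C
Reagents that add atoms: none
Why: SmI2 reduction of an α-hydroxy ketone: the C11 ketyl expels the benzylic hydroxide and the samarium enolate is protonated by methanol; the C13 configuration is of no consequence because C13 becomes trigonal in step 12.

Step 11
Reactants: 15 tricyclic keto ketal
Product: 16 C13,C18-dibromide (epimer mixture, used crude)
Conditions: N-bromosuccinimide (2.2 equiv), AIBN (5 mol %), PhCF3, 80 °C, visible light
Reagents that add atoms: N-bromosuccinimide (O=C1CCC(=O)N1Br)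
Why: Wohl–Ziegler radical bromination of the two benzylic C–H positions flanking C6, as for 2,3-dialkyl-1,4-dimethoxybenzenes; the non-polar medium disfavours ring bromination, and neither bromide has a β-hydrogen, so they cannot eliminate.

Step 12
Reactants: 16 C13,C18-dibromide; 17 1,1,3,3-tetrabromoacetone
Product: 20 tetracyclic C11,C15-diketone C7-ketal, via 2H-indene 18 (not isolated), via dibromo cycloadduct 19 (not isolated)
Conditions: Zn–Cu couple (8 equiv), DME, −10 → 25 °C, 16 and 17 (3 equiv) added together over 2 h; then fresh Zn–Cu couple, NH4Cl, MeOH, 25 °C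
Reagents that add atoms: none
Why: Proposed new method: zinc reduces the C13 α-bromo ketone to its zinc enolate, which expels the C18 bromide through the benzene ring (or the C18 benzylzinc expels the C13 bromide) to give the ortho-quinoid 2H-indene 18, while the same metal turns 17 into a bromo-substituted zinc oxyallyl cation. The closest known reactions are the (4+3) cycloadditions of such cations with cyclopentadienes, furans and isobenzofurans, and the trapping by dienophiles of 2,2-disubstituted 2H-indenes made by zinc debromination of 1,3-dibromoindanes; their combination is new. The cation bonds through its two termini to C13 and C18, in concert or by first attack at C13 to give an ortho-methoxy-stabilised C18 benzylic cation that the zinc enolate then captures, and in either case the benzene ring is restored, which drives the addition. Ring C closes in the (4+3) mode as the six-membered half (C6, C13, C14, C15, C17, C18) of the new seven-membered carbocycle, with C6 as its one-carbon bridge. C13 and C18 are formed together and are necessarily cis because the bridge spans one face; their absolute sense is relayed from C6, since the three-carbon unit should add to the diene face that carries the C5 methylene and not the face screened by the C7 spiro-dioxolane and ring B. The step needs this facial selectivity and needs capture of 18 to outrun its dimerisation and the plain reduction of 16, which slow addition into excess cation precursor should secure, helped by the fact that C6 carries no hydrogen and 18 cannot tautomerise to a 1H-indene. The bromines left at C14 and C17 of 19 are reduced off in the same flask, so their configuration does not matter.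

Step 13
Reactants: 20 tetracyclic C11,C15-diketone C7-ketal
Product: 21 C9=C10 enone
Conditions: IBX (2.5 equiv), 4-methoxypyridine N-oxide (2.5 equiv), DMSO, 25 °C
Reagents that add atoms: none
Why: IBX dehydrogenation of a ketone to the enone; only the C11 ketone can react, because desaturation at C15 would need a double bond to quaternary C13 or to bridgehead C18 (Bredt's rule).

Step 14
Reactants: 21 C9=C10 enone
Product: 22 C15 enol triflate (C15=C17)
Conditions: KN(SiMe3)2 (1.1 equiv), THF, −78 °C; PhNTf2 (1.2 equiv), −78 → 0 °C
Reagents that add atoms: N-phenylbis(trifluoromethanesulfonimide) (O=S(=O)(N(c1ccccc1)S(=O)(=O)C(F)(F)F)C(F)(F)F)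
Why: Kinetic enolisation and O-triflation; C15 is the only enolisable carbonyl because the enone has no α' or γ hydrogen, and the bulky amide should remove a C17 hydrogen rather than one at C14, which is neopentylic and gauche to the C11 substituent on quaternary C13.

Step 15
Reactants: 22 C15 enol triflate
Product: 23 C15-methyl alkene
Conditions: Me4Sn (3 equiv), Pd(PPh3)4 (5 mol %), LiCl (3 equiv), DMF, 70 °C
Reagents that add atoms: tetramethylstannane (C[Sn](C)(C)C)
Why: Stille coupling of an alkenyl triflate; the neutral conditions leave the enone, the ketal and the silyl ether untouched, where a methylcuprate would add to the enone.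

Step 16
Reactants: 23 C15-methyl alkene
Product: 24 primary alcohol
Conditions: HF·pyridine, pyridine, THF, 0 → 25 °C
Reagents that add atoms: none
Why: Fluoride cleavage of the silyl ether under buffered, non-basic conditions, which avoids alkoxide addition to the enone and keeps the ketal.

Step 17
Reactants: 24 primary alcohol
Product: 25 aldehyde
Conditions: Dess–Martin periodinane, NaHCO3, CH2Cl2, 0 → 25 °C
Reagents that add atoms: none
Why: Dess–Martin oxidation of the primary alcohol to the aldehyde without over-oxidation or epimerisable centres at risk.

Step 18
Reactants: 25 aldehyde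
Product: 26 allylsilane ketal (mixture of alkene isomers at C4=C2)
Conditions: EtPPh3Br, n-BuLi, THF, 0 °C; ICH2SiMe3; n-BuLi, −78 °C; then 25, −78 → 25 °C
Reagents that add atoms: ethyltriphenylphosphonium bromide (CC[P+](c1ccccc1)(c1ccccc1)c1ccccc1.[Br-]); (iodomethyl)trimethylsilane (C[Si](C)(C)CI)
Why: Wittig olefination with a β-silyl ylide made in the flask by alkylating the ethylidene ylide and deprotonating again; the aldehyde reacts far faster than the hindered, non-enolisable enone, and the alkene geometry is irrelevant for the next steps.

Step 19
Reactants: 26 allylsilane ketal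
Product: 27 allylsilane enedione
Conditions: pyridinium p-toluenesulfonate (0.3 equiv), acetone–H2O (10:1), 50 °C
Reagents that add atoms: water (O)
Why: Mild acid-catalysed ketal hydrolysis unmasks the C7 ketone only after the ylide chemistry is finished; the weak acid is chosen to spare the allylsilane from protodesilylation.

Step 20
Reactants: 27 allylsilane enedione
Product: 28 di-O-methyl ether of the target
Conditions: EtAlCl2 (1.5 equiv), CH2Cl2, −78 → −30 °C; aq. NaHCO3
Reagents that add atoms: none
Why: Intramolecular Hosomi–Sakurai conjugate addition: the Lewis acid activates the C11 carbonyl, C4 attacks C9 in a 5-exo-trig closure across a chair-like ring B with C5 axial, and loss of silicon leaves the isopropenyl group. C9 is fixed by the cage, and C4 is set by the open antiperiplanar transition state in which C2 points away from ring B toward the flat C7 carbonyl, giving the exo isopropenyl group.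

Step 21
Reactants: 28 di-O-methyl ether of the target
Product: 30 CNP0287617.1 (target), via quinone 29 (not isolated)
Conditions: (NH4)2Ce(NO3)6 (2.5 equiv), MeCN–H2O, 0 °C; then Na2S2O4, H2O–EtOAc, 25 °C, argon
Reagents that add atoms: water (O)
Why: Oxidative demethylation of the 1,4-dimethoxyarene to the quinone, with water as oxygen source, followed by dithionite reduction to the hydroquinone; the brief cold oxidation should leave the ketones and the two unactivated alkenes intact.

## Compound list

1 | 4,7-dimethoxy-1-indanone | COc1ccc(OC)c2c1CCC2=O | starting material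
2 | dimethyl carbonate | COC(=O)OC | starting material
3 | methyl 4,7-dimethoxy-1-oxoindane-2-carboxylate (racemic) | COC(=O)C1Cc2c(OC)ccc(OC)c2C1=O | intermediate
4 | allyl acetate | C=CCOC(C)=O | starting material
5 | methyl (S)-2-allyl-4,7-dimethoxy-1-oxoindane-2-carboxylate | C=CC[C@@]1(C(=O)OC)C(=O)c2c(OC)ccc(OC)c2C1 | intermediate
6 | methyl 4,7-dimethoxy-1-oxo-2-(2-oxoethyl)indane-2-carboxylate (C6 as in 5) | O=CC[C@@]1(C(=O)OC)C(=O)c2c(OC)ccc(OC)c2C1 | intermediate (not isolated)
7 | methyl 1-hydroxy-2-(2-hydroxyethyl)-4,7-dimethoxyindane-2-carboxylate (C6 as in 5; C13 epimers) | OCC[C@@]1(C(=O)OC)C(O)c2c(OC)ccc(OC)c2C1 | intermediate (not isolated)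
8 | 1'-hydroxy-4',7'-dimethoxy-1',3'-dihydrospiro[oxolane-3,2'-inden]-2-one (C6 as in 5; C13 epimers) | O=C1OCC[C@]12C(O)c3c(OC)ccc(OC)c3C2 | intermediate
9 | 1-[1-hydroxy-2-(2-hydroxyethyl)-4,7-dimethoxyindan-2-yl]pent-4-en-1-one (C6 as in 5; C13 epimers) | C=CCCC(=O)[C@]1(CCO)C(O)c2c(OC)ccc(OC)c2C1 | intermediate
10 | 1-[2-(2-{[tert-butyl(dimethyl)silyl]oxy}ethyl)-1-hydroxy-4,7-dimethoxyindan-2-yl]pent-4-en-1-one | C=CCCC(=O)[C@]1(CCO[Si](C)(C)C(C)(C)C)C(O)c2c(OC)ccc(OC)c2C1 | intermediate
11 | 2-(2-{[tert-butyl(dimethyl)silyl]oxy}ethyl)-4,7-dimethoxy-2-(pent-4-enoyl)indan-1-one | C=CCCC(=O)[C@]1(CCO[Si](C)(C)C(C)(C)C)C(=O)c2c(OC)ccc(OC)c2C1 | intermediate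
12 | 2-[2-(but-3-enyl)-1,3-dioxolan-2-yl]-2-(2-{[tert-butyl(dimethyl)silyl]oxy}ethyl)-4,7-dimethoxyindan-1-one | C=CCCC1(OCCO1)[C@]2(CCO[Si](C)(C)C(C)(C)C)C(=O)c3c(OC)ccc(OC)c3C2 | intermediate
13 | 3-{2-[2-(2-{[tert-butyl(dimethyl)silyl]oxy}ethyl)-4,7-dimethoxy-1-oxoindan-2-yl]-1,3-dioxolan-2-yl}propanal | O=CCCC1(OCCO1)[C@]2(CCO[Si](C)(C)C(C)(C)C)C(=O)c3c(OC)ccc(OC)c3C2 | intermediate
14 | tricyclic α-ketol: rings B and D cis-fused, C7 dioxolane, C11 ketone, C13 hydroxyl, C6 silyloxyethyl arm | CC(C)(C)[Si](C)(C)OCC[C@@]23C4(OCCO4)CCC(=O)[C@]2(O)c2c(OC)ccc(OC)c2C3 | intermediate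
15 | tricyclic keto ketal: as 14 with hydrogen on C13 (cis-fused, epimerisable) | CC(C)(C)[Si](C)(C)OCC[C@@]23C4(OCCO4)CCC(=O)[C@@H]2c2c(OC)ccc(OC)c2C3 | intermediate
16 | C13,C18-dibromide of 15 (bromide epimers) | CC(C)(C)[Si](C)(C)OCC[C@@]23C4(OCCO4)CCC(=O)C2(Br)c2c(OC)ccc(OC)c2C3Br | intermediate
17 | 1,1,3,3-tetrabromoacetone | O=C(C(Br)Br)C(Br)Br | starting material
18 | 2H-indene: C13=C26 and C18=C19 ortho-quinoid diene, C6 sp3 with arm and ring B | CC(C)(C)[Si](C)(C)OCC[C@@]23C4(OCCO4)CCC(=O)C2=C2C(OC)=CC=C(OC)C2=C3 | intermediate (not isolated)
19 | C14,C17-dibromo cycloadduct (bromide epimers) | CC(C)(C)[Si](C)(C)OCC[C@@]23C4(OCCO4)CCC(=O)[C@@]21C(Br)C(=O)C(Br)[C@@H]3c2c(OC)ccc(OC)c21 | intermediate (not isolated)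
20 | tetracyclic C11,C15-diketone with C7 dioxolane (C6, C13, C18 as in the target) | CC(C)(C)[Si](C)(C)OCC[C@@]23C4(OCCO4)CCC(=O)[C@@]21CC(=O)C[C@@H]3c2c(OC)ccc(OC)c21 | intermediate
21 | C9=C10 enone of 20 | CC(C)(C)[Si](C)(C)OCC[C@@]23C4(OCCO4)C=CC(=O)[C@@]21CC(=O)C[C@@H]3c2c(OC)ccc(OC)c21 | intermediate
22 | C15 enol triflate (C15=C17) of 21 | CC(C)(C)[Si](C)(C)OCC[C@@]23C4(OCCO4)C=CC(=O)[C@@]21CC(OS(=O)(=O)C(F)(F)F)=C[C@@H]3c2c(OC)ccc(OC)c21 | intermediate
23 | C15-methyl alkene with enone, C7 dioxolane and silyl ether | CC(C)(C)[Si](C)(C)OCC[C@@]23C4(OCCO4)C=CC(=O)[C@@]21CC(C)=C[C@@H]3c2c(OC)ccc(OC)c21 | intermediate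
24 | primary alcohol from 23 | OCC[C@@]23C4(OCCO4)C=CC(=O)[C@@]21CC(C)=C[C@@H]3c2c(OC)ccc(OC)c21 | intermediate
25 | C4 aldehyde | O=CC[C@@]23C4(OCCO4)C=CC(=O)[C@@]21CC(C)=C[C@@H]3c2c(OC)ccc(OC)c21 | intermediate
26 | allylsilane ketal: C6 arm CH2–CH=C(CH3)–CH2SiMe3 (alkene isomers) | C[Si](C)(C)CC(C)=CC[C@@]23C4(OCCO4)C=CC(=O)[C@@]21CC(C)=C[C@@H]3c2c(OC)ccc(OC)c21 | intermediate
27 | allylsilane enedione (C7 and C11 ketones, C9=C10) | C[Si](C)(C)CC(C)=CC[C@@]23C(=O)C=CC(=O)[C@@]21CC(C)=C[C@@H]3c2c(OC)ccc(OC)c21 | intermediate
28 | 20,24-di-O-methyl ether of the target (all five stereocentres as in the target) | C=C(C)[C@H]1C[C@@]23C(=O)[C@@H]1CC(=O)[C@@]21CC(C)=C[C@@H]3c2c(OC)ccc(OC)c21 | intermediate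
29 | quinone corresponding to the target | C=C(C)[C@H]1C[C@@]23C(=O)[C@@H]1CC(=O)[C@@]21CC(C)=C[C@@H]3C=2C(=O)C=CC(=O)C=21 | intermediate (not isolated)
30 | CNP0287617.1 | C=C(C)[C@H]1C[C@@]23C(=O)[C@@H]1CC(=O)[C@@]21CC(C)=C[C@@H]3c2c(O)ccc(O)c21 | target

## Step count and least certain steps

Total: 21 steps. Longest linear sequence: 21 steps, from 1.

**Step 12 (key step).** The transient diene may be reduced or may dimerise before it meets the cation. Its acyl group at C13 makes it a weaker partner for an electrophile, the cation may close through oxygen, and the facial preference may be modest. Fallback by known chemistry, setting out from 15: alkylation of the C13 enolate (KOC(CH3)3, NaI, THF) with 2-(chloromethyl)allyl-trimethylsilane should give the C13 allylsilane F1, on the face that keeps rings B and D cis. DDQ then removes hydride from C18, the only benzylic C–H left, and the allylsilane captures the cation to close ring C as the C15 methylidene tetracycle F2. Ozonolysis of F2 returns to the route at 20.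

**Step 9.** Addition of the acyl-anion equivalent to the hindered, electron-rich C13 ketone may be slow, so that intermolecular self-condensation of the aldehyde takes over. Fallback from 13: SmI2-mediated pinacol cyclisation should give the cis-diol F3, and Dess–Martin oxidation of its secondary C11 hydroxyl returns to the route at 14.

**Step 14.** Competing deprotonation at C14 would give the regioisomeric triflate. Fallback from 21: Wittig methylenation of the C15 ketone with Ph3P=CH2 (the enone is neopentylic and cannot be enolised) should give the exocyclic alkene F4. Cobalt hydride-catalysed isomerisation (Co(salen)Cl, PhSiH3) then moves the double bond into the ring by hydrogen-atom abstraction from the less hindered C17, returning to the route at 23.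

**Step 19.** Protodesilylation of the allylsilane may compete with hydrolysis of the deactivated ketal. Fallback from 23, which removes the acid step from the allylsilane stage:
- conjugate reduction of the enone with [(Ph3P)CuH]6 gives the saturated ketone F5;
- aqueous HCl in THF removes silyl ether and ketal to give the hydroxy diketone F6;
- Dess–Martin oxidation gives the aldehyde F7;
- the Wittig reaction of step 18 gives the allylsilane diketone F8;
- IBX dehydrogenation of the 1,4-diketone returns to the route at 27.

**Step 20.** The nucleophile may attack C10 instead of C9, giving a bicyclo[2.2.2]octane, or the exo/endo preference at C4 may be poor. Fallback from 25, which puts C4 under thermodynamic control: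
- Wittig reaction with Ph3P=C(OCH3)CH3 gives the methyl enol ether F9;
- aqueous acid hydrolyses enol ether and ketal to the methyl ketone enedione F10;
- DBU effects the intramolecular Michael addition of C4 to C9 and equilibrates the acetyl group to the exo position, giving F11;
- methylenation of the unhindered acetyl group with Ph3P=CH2 returns to the route at 28.

## Further compounds

F1 | step 12 | C13-[2-(trimethylsilylmethyl)allyl] derivative of 15 | CC(C)(C)[Si](C)(C)OCC[C@@]23C4(OCCO4)CCC(=O)[C@]2(CC(=C)C[Si](C)(C)C)c2c(OC)ccc(OC)c2C3
F2 | step 12 | C15-methylidene analogue of 20 | CC(C)(C)[Si](C)(C)OCC[C@@]23C4(OCCO4)CCC(=O)[C@@]21CC(=C)C[C@@H]3c2c(OC)ccc(OC)c21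
F3 | step 9 | C11,C13-diol (pinacol product; C11 epimers) | CC(C)(C)[Si](C)(C)OCC[C@@]23C4(OCCO4)CCC(O)[C@]2(O)c2c(OC)ccc(OC)c2C3
F4 | step 14 | C15-methylidene enone | CC(C)(C)[Si](C)(C)OCC[C@@]23C4(OCCO4)C=CC(=O)[C@@]21CC(=C)C[C@@H]3c2c(OC)ccc(OC)c21
F5 | step 19 | C9,C10-dihydro derivative of 23 | CC(C)(C)[Si](C)(C)OCC[C@@]23C4(OCCO4)CCC(=O)[C@@]21CC(C)=C[C@@H]3c2c(OC)ccc(OC)c21
F6 | step 19 | hydroxy 1,4-diketone | OCC[C@@]23C(=O)CCC(=O)[C@@]21CC(C)=C[C@@H]3c2c(OC)ccc(OC)c21
F7 | step 19 | aldehyde 1,4-diketone | O=CC[C@@]23C(=O)CCC(=O)[C@@]21CC(C)=C[C@@H]3c2c(OC)ccc(OC)c21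
F8 | step 19 | allylsilane 1,4-diketone (alkene isomers) | C[Si](C)(C)CC(C)=CC[C@@]23C(=O)CCC(=O)[C@@]21CC(C)=C[C@@H]3c2c(OC)ccc(OC)c21
F9 | step 20 | methyl enol ether ketal (alkene isomers) | COC(C)=CC[C@@]23C4(OCCO4)C=CC(=O)[C@@]21CC(C)=C[C@@H]3c2c(OC)ccc(OC)c21
F10 | step 20 | 3-oxobutyl enedione | CC(=O)CC[C@@]23C(=O)C=CC(=O)[C@@]21CC(C)=C[C@@H]3c2c(OC)ccc(OC)c21
F11 | step 20 | C4 exo-acetyl analogue of 28 | CC(=O)[C@H]1C[C@@]23C(=O)[C@@H]1CC(=O)[C@@]21CC(C)=C[C@@H]3c2c(OC)ccc(OC)c21
A1 | alternative 1 | aryl bis(pinacol boronate) of the complete skeleton | C=C(C)[C@H]1C[C@@]23C(=O)[C@@H]1CC(=O)[C@@]21CC(C)=C[C@@H]3c2c(B4OC(C)(C)C(C)(C)O4)ccc(B5OC(C)(C)C(C)(C)O5)c21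
A2 | alternative 1 | cage diyne with (pinacolboryl)ethynyl groups on C13 and C18 | C=C(C)[C@H]1C[C@@]23C(=O)[C@@H]1CC(=O)[C@@]2(C#CB4OC(C)(C)C(C)(C)O4)CC(C)=C[C@@H]3C#CB5OC(C)(C)C(C)(C)O5
A3 | alternative 1 | ethyne | C#C
A4 | alternative 2 | pentacyclic C4-acetyl enone with C7 dimethyl ketal | CC(=O)C1=C[C@@]23C(OC)(OC)[C@@H]1CC(=O)[C@@]21CC(C)=C[C@@H]3c2c(OC)ccc(OC)c21
A5 | alternative 2 | benzocycloheptene with C13 chloride, C11 triethylsilyl enol ether and C18 cyclopentadienone ketal | CC(=O)C1=CC(OC)(OC)C(=C1)[C@@H]2C=C(C)CC(Cl)(C(=C)O[Si](CC)(CC)CC)c3c(OC)ccc(OC)c32
A6 | alternative 3 | tetracyclic triketone with C6 prenyl group | CC(C)=CC[C@@]23C(=O)CCC(=O)[C@@]21CC(=O)C[C@@H]3c2c(OC)ccc(OC)c21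
A7 | alternative 3 | 3,6-dimethoxybenzyne | COC1=CC=C(OC)C#C1
A8 | alternative 3 | bicyclic C11 trimethylsilyl enol ether with ring C enone | CC(C)=CC[C@]12C=CC(=O)CC1=C(O[Si](C)(C)C)CCC2=O
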